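**Plan**
1. Hardest feature: ring C carries oxygen on three contiguous carbons, C2, C3 and C4 (a dissonant 1,2-O,O pattern). Four oxygens (3-OMe, 5-OH, 7-OMe, 4'-O-prenyl) must also end up different, next to an aryl prenyl ether that is labile to acid, heat and oxidants.
2. Retrosynthesis: cut 3-O–CH3, then cut O1–C2 and C2–C3 together. C2 with ring B leaves as a benzylidene (sulfonium ylide), and ring C contracts to the five-membered keto lactone 4-hydroxy-6-methoxybenzofuran-2,3-dione. Its C4–C4a and C3–O1 bonds are then cut to oxalyl chloride and 3,5-dimethoxyphenol.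
3. Forward: ring A is bought, the oxalyl ring is fused on and the peri methyl ether is cleaved. A one-carbon ring expansion (5 → 6) then forms ring C and brings in the already prenylated ring B, and O3 is methylated last.
4. Enabling feature: C3–C4 is an intact oxalyl unit. C2 is a benzylic carbon bound to O1 and to the p-alkoxyphenyl ring B, so it can act first as a carbanion (bond to C3) and then as an electrophile (bond to O1). The opened ring A has two homotopic ortho oxygens, so closure has one outcome and leaves 5-OH free.
5. Stereochemistry: there is none to set.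

Key step: step 5

Remark: the target has no stereocentre and no stereogenic double bond (the prenyl C=C carries two methyl groups), so it is achiral and no enantiomer has to be chosen.

Step 1
Reactants: 1 3,5-dimethoxyphenol; 2 oxalyl chloride
Product: 4 4,6-dimethoxy-1-benzofuran-2,3-dione, via aryl chlorooxoacetate 3 (not isolated)
Conditions: (COCl)2 (3 equiv), ClCH2CH2Cl, 0 °C → reflux
Reagents that add atoms: none
Why: O-acylation followed by intramolecular Friedel–Crafts acylation at the doubly activated ortho carbon (the phenol counterpart of the Stollé isatin synthesis) should close the keto lactone, and the two ortho positions of 1 are equivalent, so only one product can form.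

Step 2
Reactants: 4 4,6-dimethoxy-1-benzofuran-2,3-dione
Product: 5 4-hydroxy-6-methoxy-1-benzofuran-2,3-dione
Conditions: BCl3 (1.2 equiv), CH2Cl2, −78 → 0 °C; cold 1 M HCl; toluene azeotrope
Reagents that add atoms: none
Why: Chelation-directed ether cleavage, as in the selective ortho-demethylation of o-methoxyaryl ketones, in which BCl3 binds between the C3 ketone oxygen and the peri 4-OMe so that chloride removes only that methyl group, and any acid formed by hydrolysis on work-up should relactonise on azeotropic drying.

Step 3
Reactants: 6 4-hydroxybenzyl alcohol; 7 prenyl bromide (1-bromo-3-methylbut-2-ene)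
Product: 8 [4-(3-methylbut-2-en-1-yloxy)phenyl]methanol
Conditions: K2CO3, acetone, reflux
Reagents that add atoms: none
Why: Williamson ether synthesis, in which carbonate deprotonates only the phenol and not the benzylic alcohol, and the primary allylic bromide reacts by SN2 at oxygen.

Step 4
Reactants: 8 [4-(3-methylbut-2-en-1-yloxy)phenyl]methanol
Product: 10 1-{[4-(3-methylbut-2-en-1-yloxy)phenyl]methyl}thiolan-1-ium tetrafluoroborate, via benzylic bromide 9 (not isolated)
Conditions: CBr4, PPh3, CH2Cl2, 0 °C; then tetrahydrothiophene, NaBF4, acetone, rt; trituration with Et2O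
Reagents that add atoms: carbon tetrabromide, BrC(Br)(Br)Br (bromine of 9); tetrahydrothiophene, C1CCSC1; sodium tetrafluoroborate, [Na+].F[B-](F)(F)F
Why: The neutral Appel bromination spares the acid-labile prenyl ether, and S-alkylation of the sulfide by the reactive p-alkoxybenzyl bromide with exchange to non-nucleophilic BF4− (which blocks the reverse reaction) should give a salt that trituration frees from the neutral by-products.

Step 5
Reactants: 5 4-hydroxy-6-methoxy-1-benzofuran-2,3-dione; 10 1-{[4-(3-methylbut-2-en-1-yloxy)phenyl]methyl}thiolan-1-ium tetrafluoroborate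
Product: 13 3,5-dihydroxy-7-methoxy-2-[4-(3-methylbut-2-en-1-yloxy)phenyl]-4H-chromen-4-one, via sulfonium benzylide 11 (not isolated), via diketo sulfonium ylide 12 (not isolated)
Conditions: 10 (1.1 equiv), NaHMDS (2.1 equiv), THF, −78 °C; add 5, −78 → 0 °C; AcOH (1.0 equiv), 50 °C, N2
Reagents that add atoms: none
Why: Proposed new method: the benzylide 11 (C2 as carbanion) should add to the lactone carbonyl of 5 (future C3), the adduct expels the aryloxide O1 and loses the now very acidic C2–H, so that acyl substitution ends irreversibly in the diketo-stabilised ylide 12. Buffering with AcOH allows C-protonation, which turns the same carbon into an α-keto, p-alkoxybenzylic sulfonium electrophile; an ortho phenoxide displaces tetrahydrothiophene and the flavan-3,4-dione so formed tautomerises to the aromatic 3-hydroxy-4-pyranone, the thermodynamic sink of all species at this oxidation level. The closest known reaction types are the acylation of sulfur ylides by esters, lactones and lactams followed by intramolecular X–H insertion (one-carbon ring expansion of lactams; benzofuran-3-ones from salicylate-derived keto ylides) and the last ring closure of the Auwers flavonol synthesis, where an o-hydroxyaryl 1,2-diketone closes on a benzylic leaving group; new is the use of an aryl-substituted sulfonium ylide on a benzofuran-2,3-dione. Ring C closes 6-exo-tet (O1 attacks C2, the C2–S bond lies outside the ring); C2 is stereogenic only in passing and becomes sp2, so no stereocontrol is needed. The step needs attack at the lactone and not at the ketone carbonyl: the ketone is the peri-hindered, vinylogous-carbonate carbonyl of a 2,4,6-trioxygenated ring and is deactivated further as the 4-phenoxide, and its betaine can revert, whereas the α-keto aryl ester is strongly activated and its substitution is made irreversible by proton loss. Ring opening makes the two ortho oxygens of ring A homotopic, so closure through either gives the same product and the unused one becomes the chelated 5-OH.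

Step 6
Reactants: 13 3,5-dihydroxy-7-methoxy-2-[4-(3-methylbut-2-en-1-yloxy)phenyl]-4H-chromen-4-one
Product: 14 5-hydroxy-3,7-dimethoxy-2-[4-(3-methylbut-2-en-1-yloxy)phenyl]-4H-chromen-4-one (target)
Conditions: MeI (1.05 equiv), K2CO3 (1.1 equiv), acetone, rt
Reagents that add atoms: iodomethane, CI
Why: Chemoselective Williamson O-methylation, since 3-OH is the more acidic and only weakly hydrogen-bonded hydroxyl whereas 5-OH is locked in a six-membered chelate with C4=O, so one equivalent of MeI should alkylate O3 only, in line with the usual reactivity order of flavonol hydroxyls.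

**Compound list**
1 | 3,5-dimethoxyphenol | COc1cc(O)cc(OC)c1 | starting material
2 | oxalyl chloride | O=C(Cl)C(=O)Cl | starting material
3 | 3,5-dimethoxyphenyl chlorooxoacetate | COc1cc(OC)cc(OC(=O)C(=O)Cl)c1 | intermediate
4 | 4,6-dimethoxy-1-benzofuran-2,3-dione | COc1cc(OC)c2C(=O)C(=O)Oc2c1 | intermediate
5 | 4-hydroxy-6-methoxy-1-benzofuran-2,3-dione | COc1cc(O)c2C(=O)C(=O)Oc2c1 | intermediate
6 | 4-hydroxybenzyl alcohol | OCc1ccc(O)cc1 | starting material
7 | prenyl bromide (1-bromo-3-methylbut-2-ene) | CC(C)=CCBr | starting material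
8 | [4-(3-methylbut-2-en-1-yloxy)phenyl]methanol | CC(C)=CCOc1ccc(CO)cc1 | intermediate
9 | 1-(bromomethyl)-4-(3-methylbut-2-en-1-yloxy)benzene | CC(C)=CCOc1ccc(CBr)cc1 | intermediate
10 | 1-{[4-(3-methylbut-2-en-1-yloxy)phenyl]methyl}thiolan-1-ium tetrafluoroborate | CC(C)=CCOc1ccc(C[S+]2CCCC2)cc1.F[B-](F)(F)F | intermediate
11 | thiolan-1-ium [4-(3-methylbut-2-en-1-yloxy)phenyl]methylide | CC(C)=CCOc1ccc([CH-][S+]2CCCC2)cc1 | intermediate
12 | 1-(2,6-dihydroxy-4-methoxyphenyl)-3-[4-(3-methylbut-2-en-1-yloxy)phenyl]-3-(thiolan-1-ium-1-yl)propane-1,2-dion-3-ide (written in neutral form) | COc1cc(O)c(C(=O)C(=O)[C-](c2ccc(OCC=C(C)C)cc2)[S+]2CCCC2)c(O)c1 | intermediate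
13 | 3,5-dihydroxy-7-methoxy-2-[4-(3-methylbut-2-en-1-yloxy)phenyl]-4H-chromen-4-one | COc1cc(O)c2c(=O)c(O)c(-c3ccc(OCC=C(C)C)cc3)oc2c1 | intermediate
14 | 5-hydroxy-3,7-dimethoxy-2-[4-(3-methylbut-2-en-1-yloxy)phenyl]-4H-chromen-4-one | COc1cc(O)c2c(=O)c(OC)c(-c3ccc(OCC=C(C)C)cc3)oc2c1 | target

**Step count**
Total step count: 6. Longest linear sequence: 4 (steps 1, 2, 5, 6 or steps 3, 4, 5, 6).

**Steps most likely to fail**

Step 5 (Proposed new method).
- The ylide may add to the ketone carbonyl and close irreversibly to a three-membered ring.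
- The first adduct at the lactone carbon may close in the same way before the aryloxide leaves.
- The reaction may rest at the stabilised ylide without C–O closure.

The fallback uses known chemistry (Baker–Venkataraman logic with late prenylation). It sets out from 1 and comes back at 14. Compound 1 is C-acylated ortho to the hydroxyl with methoxyacetyl chloride and TiCl4 to 1-(2-hydroxy-4,6-dimethoxyphenyl)-2-methoxyethan-1-one F1. Esterification with commercial 4-(benzyloxy)benzoyl chloride in pyridine gives 2-(methoxyacetyl)-3,5-dimethoxyphenyl 4-(benzyloxy)benzoate F2. KOH in pyridine rearranges this to 1-[4-(benzyloxy)phenyl]-3-(2-hydroxy-4,6-dimethoxyphenyl)-2-methoxypropane-1,3-dione F3 (racemic, enolisable). Cyclodehydration with catalytic H2SO4 in AcOH gives 2-[4-(benzyloxy)phenyl]-3,5,7-trimethoxy-4H-chromen-4-one F4. BCl3 at low temperature removes the chelated 5-O-methyl group and the benzyl group to give 5-hydroxy-2-(4-hydroxyphenyl)-3,7-dimethoxy-4H-chromen-4-one F5. Compound 7 with K2CO3 then alkylates only the unchelated 4'-OH to give 14.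

Step 2.
- The lactone may open hydrolytically during the boron work-up.
- Both methyl ethers may be cleaved.

The fallback moves the demethylation to the robust flavone stage and brings in the prenyl group last. It sets out from 4 and comes back at 14. Commercial 4-(benzyloxy)benzyl chloride, tetrahydrothiophene and NaBF4 give 1-{[4-(benzyloxy)phenyl]methyl}thiolan-1-ium tetrafluoroborate F6. Its ylide (one equivalent of NaHMDS, since no acidic OH is present) ring-expands 4 as in step 5 to 2-[4-(benzyloxy)phenyl]-3-hydroxy-5,7-dimethoxy-4H-chromen-4-one F7. MeI and K2CO3 give 2-[4-(benzyloxy)phenyl]-3,5,7-trimethoxy-4H-chromen-4-one F4. BCl3 gives 5-hydroxy-2-(4-hydroxyphenyl)-3,7-dimethoxy-4H-chromen-4-one F5, and 7 with K2CO3 gives 14.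

Step 1.
- The reaction may stop after O-acylation.
- Two phenols may be consumed per oxalyl chloride.
- Intermolecular C-acylation may compete.

The fallback forms the C–C bond first and the lactone last. It sets out from 1 and comes back at 4. TiCl4-mediated ortho-acylation of 1 with ethyl chlorooxoacetate gives ethyl 2-(2-hydroxy-4,6-dimethoxyphenyl)-2-oxoacetate F8. LiOH in aqueous THF gives 2-(2-hydroxy-4,6-dimethoxyphenyl)-2-oxoacetic acid F9. DCC in CH2Cl2 closes the lactone to 4.

**Further compounds**
F1 | step 5 | 1-(2-hydroxy-4,6-dimethoxyphenyl)-2-methoxyethan-1-one | COCC(=O)c1c(O)cc(OC)cc1OC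
F2 | step 5 | 2-(methoxyacetyl)-3,5-dimethoxyphenyl 4-(benzyloxy)benzoate | COCC(=O)c1c(OC(=O)c2ccc(OCc3ccccc3)cc2)cc(OC)cc1OC
F3 | step 5 | 1-[4-(benzyloxy)phenyl]-3-(2-hydroxy-4,6-dimethoxyphenyl)-2-methoxypropane-1,3-dione (racemic, enolisable) | COC(C(=O)c1ccc(OCc2ccccc2)cc1)C(=O)c1c(O)cc(OC)cc1OC
F4 | step 5 | 2-[4-(benzyloxy)phenyl]-3,5,7-trimethoxy-4H-chromen-4-one | COc1cc(OC)c2c(=O)c(OC)c(-c3ccc(OCc4ccccc4)cc3)oc2c1
F5 | step 5 | 5-hydroxy-2-(4-hydroxyphenyl)-3,7-dimethoxy-4H-chromen-4-one | COc1cc(O)c2c(=O)c(OC)c(-c3ccc(O)cc3)oc2c1
F6 | step 2 | 1-{[4-(benzyloxy)phenyl]methyl}thiolan-1-ium tetrafluoroborate | C(c1ccccc1)Oc1ccc(C[S+]2CCCC2)cc1.F[B-](F)(F)F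
F7 | step 2 | 2-[4-(benzyloxy)phenyl]-3-hydroxy-5,7-dimethoxy-4H-chromen-4-one | COc1cc(OC)c2c(=O)c(O)c(-c3ccc(OCc4ccccc4)cc3)oc2c1
F8 | step 1 | ethyl 2-(2-hydroxy-4,6-dimethoxyphenyl)-2-oxoacetate | CCOC(=O)C(=O)c1c(O)cc(OC)cc1OC
F9 | step 1 | 2-(2-hydroxy-4,6-dimethoxyphenyl)-2-oxoacetic acid | OC(=O)C(=O)c1c(O)cc(OC)cc1OC
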